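**Retrosynthetic overview**
1. The target is a trans-(2S,3S)-2,3-diaryl-2,3-dihydrobenzofuran. Its benzo ring (C3a–C7a) is a 5-substituted resorcinol in which C3a lies between the two ring oxygens (O1 and the C4 hydroxyl). The last operations are a Heck reaction at C6 (stilbene arm) and removal of the Boc, acetyl and TIPS groups (TIPS = triisopropylsilyl, Boc = tert-butoxycarbonyl).
2. Key disconnection: the single carbon C2, with its 2,4-dioxygenated aryl ring, is cut out of the furan ring (bonds C2–C3 and O1–C2). This is a (4+1) annulation of an o-quinone methide (O1, C7a, C3a, C3) with a sulfide-bound chiral benzylidene (sulfonium ylide). It closes the only ring made in the route and sets C2 and C3 together.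
3. The o-quinone methide is made in the same flask from a symmetric 2,6-bis(Boc-oxy)-4-bromobenzaldehyde and 3,5-bis(silyloxy)phenylmagnesium bromide (C3–aryl bond). The two ring oxygens are equivalent, so either one becomes O1 and the other stays as the C4 carbonate; no desymmetrisation is needed.
4. Building blocks: 4-bromo-2,6-dimethoxybenzaldehyde, 5-bromoresorcinol, 2,4-dihydroxybenzaldehyde, isothiocineole, 4-acetoxy-3-methoxystyrene.

Key step: step 7

Assumption: the (1R,4R,5R) antipode of the sulfide is taken to lead to the (2S,3S) series, by analogy with the sense of its benzylidene transfer to C=X acceptors; if the first run shows the opposite sense, the (1S,4S,5S) sulfide is used in the same steps.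

**Route**

Step 1
Reactants: 1 4-bromo-2,6-dimethoxybenzaldehyde
Product: 2 4-bromo-2,6-dihydroxybenzaldehyde
Conditions: BBr3 (3.5 equiv), CH2Cl2, −78 °C → rt; then H2O
Reagents that add atoms: none
Why: Lewis-acid cleavage of both aryl methyl ethers (assisted by chelation to the ortho formyl group) should leave the aryl bromide and, after hydrolysis, the aldehyde intact.

Step 2
Reactants: 2 4-bromo-2,6-dihydroxybenzaldehyde
Product: 3 4-bromo-2,6-bis(tert-butoxycarbonyloxy)benzaldehyde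
Conditions: Boc2O (2.3 equiv), i-Pr2NEt, DMAP (5 mol %), THF, 0 °C → rt
Reagents that add atoms: di-tert-butyl dicarbonate CC(C)(C)OC(=O)OC(=O)OC(C)(C)C
Why: DMAP-catalysed O-acylation of both phenols is the standard entry to o-Boc-oxybenzaldehydes, which serve as low-temperature o-quinone methide precursors.

Step 3
Reactants: 4 5-bromobenzene-1,3-diol
Product: 5 1-bromo-3,5-bis(triisopropylsilyloxy)benzene
Conditions: TIPSCl (2.3 equiv), imidazole, DMF, rt
Reagents that add atoms: chlorotriisopropylsilane CC(C)[Si](Cl)(C(C)C)C(C)C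
Why: Standard phenol silylation gives TIPS ethers that tolerate Grignard formation, amide bases and amines and are removed by fluoride at the end.

Step 4
Reactants: 6 2,4-dihydroxybenzaldehyde
Product: 7 2,4-bis(triisopropylsilyloxy)benzaldehyde
Conditions: TIPSOTf (2.3 equiv), 2,6-lutidine, CH2Cl2, 0 °C → rt
Reagents that add atoms: triisopropylsilyl trifluoromethanesulfonate CC(C)[Si](OS(=O)(=O)C(F)(F)F)(C(C)C)C(C)C
Why: O-silylation with a silyl triflate and a hindered pyridine base should also protect the hydrogen-bonded ortho phenol of the salicylaldehyde.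

Step 5
Reactants: 7 2,4-bis(triisopropylsilyloxy)benzaldehyde
Product: 8 [2,4-bis(triisopropylsilyloxy)phenyl]methanol
Conditions: NaBH4, THF/MeOH, 0 °C
Reagents that add atoms: none
Why: Chemoselective hydride reduction of the aldehyde gives the benzylic alcohol; at 0 °C the hindered TIPS group should not migrate from the phenolic to the benzylic oxygen.

Step 6
Reactants: 8 [2,4-bis(triisopropylsilyloxy)phenyl]methanol; 9 (1R,4R,5R)-4,7,7-trimethyl-6-thiabicyclo[3.2.1]octane (isothiocineole)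
Product: 10 (1R,4R,5R,6R)-6-[2,4-bis(triisopropylsilyloxy)benzyl]-4,7,7-trimethyl-6-thiabicyclo[3.2.1]octan-6-ium trifluoromethanesulfonate
Conditions: 9 (1.1 equiv), TfOH (1.0 equiv), CH2Cl2, −40 → 0 °C; trituration with pentane
Reagents that add atoms: trifluoromethanesulfonic acid OS(=O)(=O)C(F)(F)F
Why: Acid-mediated dehydrative S-alkylation: the electron-rich benzylic alcohol ionises on protonation and the cation is captured by the sulfide on its less hindered (exo) lone pair, which should give a single configuration at sulfur as is usual for benzylic salts of this sulfide.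

Step 7
Reactants: 5 1-bromo-3,5-bis(triisopropylsilyloxy)benzene; 3 4-bromo-2,6-bis(tert-butoxycarbonyloxy)benzaldehyde; 10 (1R,4R,5R,6R)-6-[2,4-bis(triisopropylsilyloxy)benzyl]-4,7,7-trimethyl-6-thiabicyclo[3.2.1]octan-6-ium trifluoromethanesulfonate
Product: 17 tert-butyl (2S,3S)-6-bromo-2-[2,4-bis(triisopropylsilyloxy)phenyl]-3-[3,5-bis(triisopropylsilyloxy)phenyl]-2,3-dihydro-1-benzofuran-4-yl carbonate, via arylmagnesium bromide 11 (not isolated), via magnesium alkoxide 12 (not isolated), via Boc-shifted magnesium phenoxide 13 (not isolated), via o-quinone methide 14 (not isolated), via sulfonium ylide 15 (not isolated), via sulfonium phenoxide betaine 16 (not isolated)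
Conditions: 5, Mg, THF, rt (→ 11, titrated); 3, THF, −78 °C, 11 (1.0 equiv); then 15 [from 10 (1.5 equiv), LiHMDS (1.45 equiv), THF, −78 °C] by cannula, −78 → −20 °C; aq. NH4Cl
Reagents that add atoms: none
Why: Proposed new method: the aryl Grignard 11 adds to aldehyde 3, the alkoxide 12 takes over one of the two equivalent neighbouring Boc groups, and the phenoxide 13 expels tert-butyl carbonate to give o-quinone methide 14 (the known low-temperature o-Boc-oxybenzaldehyde route to o-quinone methides); the chiral benzylic ylide 15 then attacks the exocyclic carbon of 14 in a 1,4-sense, which restores the arene and gives betaine 16. The phenoxide of 16 displaces the sulfide at the benzylic carbon in a 5-exo-tet closure, so the dihydrofuran ring forms by a formal (4+1) annulation (C2–C3 first, then O1–C2); the closest known reaction types are the base-mediated (4+1) annulation of o-quinone methides with sulfonium ylides to trans-2,3-dihydrobenzofurans and the asymmetric benzylidene transfer from sulfide-bound chiral benzylic ylides to C=O and C=N acceptors. C3 is set in the C–C bond-forming event: the bicyclic sulfide fixes the ylide conformation and shields one face of the ylide carbon, and the quinone methide approaches with its aryl group anti to the ylide aryl group, so one enantiotopic face of the methide carbon is selected. C2 is set by the same ylide face followed by inversion in the ring closure; if the electron-rich C2 aryl group makes this substitution SN1-like, closure should still give the more stable 2,3-trans isomer, so C2 follows C3. The step needs 1,4- over 1,2-addition (secured by re-aromatisation), ring closure over β-elimination of the sulfide (secured by the 5-exo geometry of the ortho phenoxide) and no choice between the ring oxygens (the two Boc-oxy groups of 3 are equivalent, and the unused one remains as the C4 carbonate).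

Step 8
Reactants: 17 tert-butyl (2S,3S)-6-bromo-2-[2,4-bis(triisopropylsilyloxy)phenyl]-3-[3,5-bis(triisopropylsilyloxy)phenyl]-2,3-dihydro-1-benzofuran-4-yl carbonate; 18 4-ethenyl-2-methoxyphenyl acetate
Product: 19 4-[(E)-2-{(2S,3S)-4-(tert-butoxycarbonyloxy)-2-[2,4-bis(triisopropylsilyloxy)phenyl]-3-[3,5-bis(triisopropylsilyloxy)phenyl]-2,3-dihydro-1-benzofuran-6-yl}ethenyl]-2-methoxyphenyl acetate
Conditions: 18 (1.3 equiv), Pd2(dba)3 (2 mol %), [(t-Bu)3PH]BF4 (8 mol %), Cy2NMe (1.5 equiv), 1,4-dioxane, rt → 45 °C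
Reagents that add atoms: none
Why: A Mizoroki–Heck reaction under mild trialkylphosphine conditions should give the (E)-stilbene by syn-insertion and syn-β-hydride elimination, and the amine base and low temperature should leave the carbonate, the acetate, the silyl ethers and both benzylic stereocentres untouched.

Step 9
Reactants: 19 4-[(E)-2-{(2S,3S)-4-(tert-butoxycarbonyloxy)-2-[2,4-bis(triisopropylsilyloxy)phenyl]-3-[3,5-bis(triisopropylsilyloxy)phenyl]-2,3-dihydro-1-benzofuran-6-yl}ethenyl]-2-methoxyphenyl acetate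
Product: 21 4-[(2S,3S)-3-(3,5-dihydroxyphenyl)-4-hydroxy-6-[(E)-2-(4-hydroxy-3-methoxyphenyl)ethenyl]-2,3-dihydro-1-benzofuran-2-yl]benzene-1,3-diol, via tetrasilylated bisphenol 20 (not isolated)
Conditions: K2CO3 (3 equiv), MeOH/THF, 0 °C; AcOH, concentrate; then TBAF/AcOH (1:1, 6 equiv), THF, 0 °C → rt, under Ar
Reagents that add atoms: none
Why: Carbonate-mediated methanolysis removes the aryl acetate and the aryl Boc carbonate while the C2 aryl ring is still silylated (so no para-quinone methide can open the furan ring), and acetic-acid-buffered fluoride then cleaves the four aryl TIPS ethers without free phenoxides; no stereocentre is touched.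

**Compound list**
1 | 4-bromo-2,6-dimethoxybenzaldehyde | COc1cc(Br)cc(OC)c1C=O | starting material
2 | 4-bromo-2,6-dihydroxybenzaldehyde | O=Cc1c(O)cc(Br)cc1O | intermediate
3 | 4-bromo-2,6-bis(tert-butoxycarbonyloxy)benzaldehyde | O=Cc1c(OC(=O)OC(C)(C)C)cc(Br)cc1OC(=O)OC(C)(C)C | intermediate
4 | 5-bromobenzene-1,3-diol | Oc1cc(O)cc(Br)c1 | starting material
5 | 1-bromo-3,5-bis(triisopropylsilyloxy)benzene | Brc1cc(O[Si](C(C)C)(C(C)C)C(C)C)cc(O[Si](C(C)C)(C(C)C)C(C)C)c1 | intermediate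
6 | 2,4-dihydroxybenzaldehyde | O=Cc1ccc(O)cc1O | starting material
7 | 2,4-bis(triisopropylsilyloxy)benzaldehyde | O=Cc1ccc(O[Si](C(C)C)(C(C)C)C(C)C)cc1O[Si](C(C)C)(C(C)C)C(C)C | intermediate
8 | [2,4-bis(triisopropylsilyloxy)phenyl]methanol | OCc1ccc(O[Si](C(C)C)(C(C)C)C(C)C)cc1O[Si](C(C)C)(C(C)C)C(C)C | intermediate
9 | (1R,4R,5R)-4,7,7-trimethyl-6-thiabicyclo[3.2.1]octane (isothiocineole) | C[C@@H]1CC[C@@H]2C[C@H]1SC2(C)C | starting material
10 | (1R,4R,5R,6R)-6-[2,4-bis(triisopropylsilyloxy)benzyl]-4,7,7-trimethyl-6-thiabicyclo[3.2.1]octan-6-ium trifluoromethanesulfonate | C(c1ccc(O[Si](C(C)C)(C(C)C)C(C)C)cc1O[Si](C(C)C)(C(C)C)C(C)C)[S@+]1C(C)(C)[C@@H]2CC[C@@H](C)[C@H]1C2.[O-]S(=O)(=O)C(F)(F)F | intermediate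
11 | [3,5-bis(triisopropylsilyloxy)phenyl]magnesium bromide | Br[Mg]c1cc(O[Si](C(C)C)(C(C)C)C(C)C)cc(O[Si](C(C)C)(C(C)C)C(C)C)c1 | intermediate
12 | bromomagnesium [4-bromo-2,6-bis(tert-butoxycarbonyloxy)phenyl][3,5-bis(triisopropylsilyloxy)phenyl]methanolate (racemic) | Br[Mg]OC(c1c(OC(=O)OC(C)(C)C)cc(Br)cc1OC(=O)OC(C)(C)C)c1cc(O[Si](C(C)C)(C(C)C)C(C)C)cc(O[Si](C(C)C)(C(C)C)C(C)C)c1 | intermediate
13 | bromomagnesium 5-bromo-3-(tert-butoxycarbonyloxy)-2-{(tert-butoxycarbonyloxy)[3,5-bis(triisopropylsilyloxy)phenyl]methyl}phenolate (racemic) | Br[Mg]Oc1cc(Br)cc(OC(=O)OC(C)(C)C)c1C(OC(=O)OC(C)(C)C)c1cc(O[Si](C(C)C)(C(C)C)C(C)C)cc(O[Si](C(C)C)(C(C)C)C(C)C)c1 | intermediate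
14 | (6Z)-3-bromo-5-(tert-butoxycarbonyloxy)-6-[3,5-bis(triisopropylsilyloxy)benzylidene]cyclohexa-2,4-dien-1-one (aryl group syn to C=O) | O=C1C=C(Br)C=C(OC(=O)OC(C)(C)C)/C1=C/c1cc(O[Si](C(C)C)(C(C)C)C(C)C)cc(O[Si](C(C)C)(C(C)C)C(C)C)c1 | intermediate
15 | ylide of 10: [2,4-bis(triisopropylsilyloxy)phenyl][(1R,4R,5R)-4,7,7-trimethyl-6-thiabicyclo[3.2.1]octan-6-ium-6-yl]methanide (exo at sulfur) | [CH-](c1ccc(O[Si](C(C)C)(C(C)C)C(C)C)cc1O[Si](C(C)C)(C(C)C)C(C)C)[S@+]1C(C)(C)[C@@H]2CC[C@@H](C)[C@H]1C2 | intermediate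
16 | betaine: 5-bromo-3-(tert-butoxycarbonyloxy)-2-{(1S,2R)-2-[2,4-bis(triisopropylsilyloxy)phenyl]-1-[3,5-bis(triisopropylsilyloxy)phenyl]-2-[(1R,4R,5R)-4,7,7-trimethyl-6-thiabicyclo[3.2.1]octan-6-ium-6-yl]ethyl}phenolate | [O-]c1cc(Br)cc(OC(=O)OC(C)(C)C)c1[C@H](c1cc(O[Si](C(C)C)(C(C)C)C(C)C)cc(O[Si](C(C)C)(C(C)C)C(C)C)c1)[C@H](c1ccc(O[Si](C(C)C)(C(C)C)C(C)C)cc1O[Si](C(C)C)(C(C)C)C(C)C)[S@+]1C(C)(C)[C@@H]2CC[C@@H](C)[C@H]1C2 | intermediate
17 | tert-butyl (2S,3S)-6-bromo-2-[2,4-bis(triisopropylsilyloxy)phenyl]-3-[3,5-bis(triisopropylsilyloxy)phenyl]-2,3-dihydro-1-benzofuran-4-yl carbonate | Brc1cc(OC(=O)OC(C)(C)C)c2c(c1)O[C@H](c1ccc(O[Si](C(C)C)(C(C)C)C(C)C)cc1O[Si](C(C)C)(C(C)C)C(C)C)[C@H]2c1cc(O[Si](C(C)C)(C(C)C)C(C)C)cc(O[Si](C(C)C)(C(C)C)C(C)C)c1 | intermediate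
18 | 4-ethenyl-2-methoxyphenyl acetate (4-acetoxy-3-methoxystyrene) | CC(=O)Oc1ccc(C=C)cc1OC | starting material
19 | 4-[(E)-2-{(2S,3S)-4-(tert-butoxycarbonyloxy)-2-[2,4-bis(triisopropylsilyloxy)phenyl]-3-[3,5-bis(triisopropylsilyloxy)phenyl]-2,3-dihydro-1-benzofuran-6-yl}ethenyl]-2-methoxyphenyl acetate | CC(=O)Oc1ccc(/C=C/c2cc(OC(=O)OC(C)(C)C)c3c(c2)O[C@H](c2ccc(O[Si](C(C)C)(C(C)C)C(C)C)cc2O[Si](C(C)C)(C(C)C)C(C)C)[C@H]3c2cc(O[Si](C(C)C)(C(C)C)C(C)C)cc(O[Si](C(C)C)(C(C)C)C(C)C)c2)cc1OC | intermediate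
20 | (2S,3S)-2-[2,4-bis(triisopropylsilyloxy)phenyl]-3-[3,5-bis(triisopropylsilyloxy)phenyl]-6-[(E)-2-(4-hydroxy-3-methoxyphenyl)ethenyl]-2,3-dihydro-1-benzofuran-4-ol | COc1cc(/C=C/c2cc(O)c3c(c2)O[C@H](c2ccc(O[Si](C(C)C)(C(C)C)C(C)C)cc2O[Si](C(C)C)(C(C)C)C(C)C)[C@H]3c2cc(O[Si](C(C)C)(C(C)C)C(C)C)cc(O[Si](C(C)C)(C(C)C)C(C)C)c2)ccc1O | intermediate
21 | 4-[(2S,3S)-3-(3,5-dihydroxyphenyl)-4-hydroxy-6-[(E)-2-(4-hydroxy-3-methoxyphenyl)ethenyl]-2,3-dihydro-1-benzofuran-2-yl]benzene-1,3-diol (CNP0136479.1) | COc1cc(/C=C/c2cc(O)c3c(c2)O[C@H](c2ccc(O)cc2O)[C@H]3c2cc(O)cc(O)c2)ccc1O | target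

**Totals**
Total step count: 9.
Longest linear sequence: 6 steps (6 → 7 → 8 → 10 → 17 → 19 → 21; steps 4, 5, 6, 7, 8, 9).

**Steps most likely to fail**

1. Step 7 (proposed new method). The ylide may add with poor facial selectivity. The betaine may lose the sulfide by β-elimination instead of closing the ring. The ylide may be consumed by the carbonate and carbon dioxide released in the flask. The quinone methide may oligomerise before it is trapped.
Fallback (known chemistry, enantioselective rhodium-carbene C–H insertion), setting out from 2, 8 and 11 and returning at 17: a double Mitsunobu etherification of 2 with 8 (PPh3, DIAD, THF) should give 4-bromo-2,6-bis{[2,4-bis(triisopropylsilyloxy)phenyl]methoxy}benzaldehyde F1. Addition of 11 (THF, −78 → 0 °C) gives the diarylmethanol F2, and Dess–Martin oxidation gives the benzophenone F3. Condensation with hydrazine hydrate (EtOH, cat. AcOH, 80 °C) gives the hydrazone F4, and MnO2 (CH2Cl2, 0 °C) oxidises it to the diaryldiazomethane F5. Without isolation, a chiral dirhodium tetracarboxylate of the N-phthaloyl-adamantylglycinate type (the antipode that gives the 3S centre) should insert the donor/donor carbene into a benzylic C–H bond of one of the two equivalent ether arms, giving the cis-(2R,3S)-dihydrobenzofuran F6. TFA with pentamethylbenzene (CH2Cl2, 0 °C) should then cleave the remaining electron-rich benzyl ether and epimerise C2 through reversible benzylic ionisation to the trans-(2S,3S)-phenol F7. Boc2O/DMAP then gives 17.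

2. Step 6. Ionisation of the very electron-rich benzylic alcohol may lead to self-alkylation of the arene rings (oligomers). Acid may strip the silyl groups. The salt may revert to cation and sulfide during isolation.
Fallback (S-alkylation by a preformed halide under neutral conditions, no Brønsted acid), setting out from 8 and returning at 10: Appel bromination (CBr4, PPh3, CH2Cl2, 0 °C) gives 1-(bromomethyl)-2,4-bis(triisopropylsilyloxy)benzene F8, which is used crude. Reaction of F8 with 9 and AgOTf (CH2Cl2, −20 °C → rt) precipitates silver bromide and gives 10.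

3. Step 9. Once the para oxygen of the C2 aryl ring is free, base or fluoride may open the furan ring through a para-quinone methide, which would epimerise C2 or remove the C3 hydrogen to give a triarylethylene. The free polyphenol may also oxidise in air under basic conditions.
Fallback (silyl-to-acetyl exchange, then neutral deacetylation), setting out from 20 (isolated after the methanolysis) and returning at 21: CsF and Ac2O (DMF, rt) cleave the silyl ethers and trap each phenoxide at once, and acetylate the two free phenols, giving the hexaacetate F9, which can be purified. Ammonium acetate in aqueous methanol (rt) then removes the aryl acetates under near-neutral conditions to give 21.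

**Further compounds**
F1 | step 7 | 4-bromo-2,6-bis{[2,4-bis(triisopropylsilyloxy)phenyl]methoxy}benzaldehyde | O=Cc1c(OCc2ccc(O[Si](C(C)C)(C(C)C)C(C)C)cc2O[Si](C(C)C)(C(C)C)C(C)C)cc(Br)cc1OCc1ccc(O[Si](C(C)C)(C(C)C)C(C)C)cc1O[Si](C(C)C)(C(C)C)C(C)C
F2 | step 7 | (4-bromo-2,6-bis{[2,4-bis(triisopropylsilyloxy)phenyl]methoxy}phenyl)[3,5-bis(triisopropylsilyloxy)phenyl]methanol (racemic) | OC(c1c(OCc2ccc(O[Si](C(C)C)(C(C)C)C(C)C)cc2O[Si](C(C)C)(C(C)C)C(C)C)cc(Br)cc1OCc1ccc(O[Si](C(C)C)(C(C)C)C(C)C)cc1O[Si](C(C)C)(C(C)C)C(C)C)c1cc(O[Si](C(C)C)(C(C)C)C(C)C)cc(O[Si](C(C)C)(C(C)C)C(C)C)c1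
F3 | step 7 | (4-bromo-2,6-bis{[2,4-bis(triisopropylsilyloxy)phenyl]methoxy}phenyl)[3,5-bis(triisopropylsilyloxy)phenyl]methanone | O=C(c1c(OCc2ccc(O[Si](C(C)C)(C(C)C)C(C)C)cc2O[Si](C(C)C)(C(C)C)C(C)C)cc(Br)cc1OCc1ccc(O[Si](C(C)C)(C(C)C)C(C)C)cc1O[Si](C(C)C)(C(C)C)C(C)C)c1cc(O[Si](C(C)C)(C(C)C)C(C)C)cc(O[Si](C(C)C)(C(C)C)C(C)C)c1
F4 | step 7 | hydrazone of F3 | NN=C(c1c(OCc2ccc(O[Si](C(C)C)(C(C)C)C(C)C)cc2O[Si](C(C)C)(C(C)C)C(C)C)cc(Br)cc1OCc1ccc(O[Si](C(C)C)(C(C)C)C(C)C)cc1O[Si](C(C)C)(C(C)C)C(C)C)c1cc(O[Si](C(C)C)(C(C)C)C(C)C)cc(O[Si](C(C)C)(C(C)C)C(C)C)c1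
F5 | step 7 | (4-bromo-2,6-bis{[2,4-bis(triisopropylsilyloxy)phenyl]methoxy}phenyl)[3,5-bis(triisopropylsilyloxy)phenyl]diazomethane | [N-]=[N+]=C(c1c(OCc2ccc(O[Si](C(C)C)(C(C)C)C(C)C)cc2O[Si](C(C)C)(C(C)C)C(C)C)cc(Br)cc1OCc1ccc(O[Si](C(C)C)(C(C)C)C(C)C)cc1O[Si](C(C)C)(C(C)C)C(C)C)c1cc(O[Si](C(C)C)(C(C)C)C(C)C)cc(O[Si](C(C)C)(C(C)C)C(C)C)c1
F6 | step 7 | (2R,3S)-6-bromo-2-[2,4-bis(triisopropylsilyloxy)phenyl]-3-[3,5-bis(triisopropylsilyloxy)phenyl]-4-{[2,4-bis(triisopropylsilyloxy)phenyl]methoxy}-2,3-dihydro-1-benzofuran (cis) | Brc1cc(OCc2ccc(O[Si](C(C)C)(C(C)C)C(C)C)cc2O[Si](C(C)C)(C(C)C)C(C)C)c2c(c1)O[C@@H](c1ccc(O[Si](C(C)C)(C(C)C)C(C)C)cc1O[Si](C(C)C)(C(C)C)C(C)C)[C@H]2c1cc(O[Si](C(C)C)(C(C)C)C(C)C)cc(O[Si](C(C)C)(C(C)C)C(C)C)c1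
F7 | step 7 | (2S,3S)-6-bromo-2-[2,4-bis(triisopropylsilyloxy)phenyl]-3-[3,5-bis(triisopropylsilyloxy)phenyl]-2,3-dihydro-1-benzofuran-4-ol | Brc1cc(O)c2c(c1)O[C@H](c1ccc(O[Si](C(C)C)(C(C)C)C(C)C)cc1O[Si](C(C)C)(C(C)C)C(C)C)[C@H]2c1cc(O[Si](C(C)C)(C(C)C)C(C)C)cc(O[Si](C(C)C)(C(C)C)C(C)C)c1
F8 | step 6 | 1-(bromomethyl)-2,4-bis(triisopropylsilyloxy)benzene | BrCc1ccc(O[Si](C(C)C)(C(C)C)C(C)C)cc1O[Si](C(C)C)(C(C)C)C(C)C
F9 | step 9 | hexaacetate of 21: 4-[(2S,3S)-4-acetoxy-6-[(E)-2-(4-acetoxy-3-methoxyphenyl)ethenyl]-3-(3,5-diacetoxyphenyl)-2,3-dihydro-1-benzofuran-2-yl]-1,3-phenylene diacetate | COc1cc(/C=C/c2cc(OC(C)=O)c3c(c2)O[C@H](c2ccc(OC(C)=O)cc2OC(C)=O)[C@H]3c2cc(OC(C)=O)cc(OC(C)=O)c2)ccc1OC(C)=O
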